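The earlier runs and the new flask were computed on assumed constants; noise was put on by code.

Whatever the flask does, the percentages of the substrate charged must add up to 100: solid, dissolved, and what has been made from it. That is my ledger, and the substrate is its limiting reagent, with the gas held.

in all of them: gas 27 mM (held)
- maple: solid substrate 0.30 M; run made earlier
- flask: solid substrate 0.20 M; time 3.0 min

maple run (percent of the solid substrate charged)

| time / s | target / % | dissolved substrate / % |
|---|---|---|
| 10.0 | 0.5 | 41.5 |
| 12.0 | 0.8 | 43.5 |
| 20.0 | 1.3 | 45.3 |
| 30.0 | 3.5 | 46.1 |
| 40.0 | 5.6 | 46.0 |

(standard deviation of a reading: 0.3 percentage points)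

- given per volume of solution although it is solid: solid substrate
- at the start none of the solid substrate is in solution
- at the start none of the gas is in solution
- dissolved substrate means what is dissolved; the solid is not counted in it

1. the target standing at 3.0 min, as a percentage of the solid substrate charged
2. concentration of dissolved substrate in solution at 1.5 min, in percent of saturation
3. the change that raises the amount of target at 3.0 min, in percent of the solid substrate charged most ("none" if none brings more than 2 percentage points) (Tuesday's / Monday's / Saturday's / Friday's / none)
4. amount of target at 3.0 min, in percent of the solid substrate charged, after Saturday's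

- Tuesday's: doubling the solubility of the solid substrate, all else as stated
- Monday's: doubling the transfer coefficient of the gas, all else as stated
- Saturday's: doubling the dissolution coefficient of the solid substrate, all else as stated
- Friday's: doubling the saturation concentration of gas, all else as stated

In the maple run at 40.0 s, the books show 46.0 % dissolved and 5.6 % target, so, with nothing else seen, I book 48.4 % as solid. The dissolved entry read 46.1 % at 30.0 s, level within the scatter of 0.3 percentage points. I therefore read its level, S = 0.138 M, as the saturation concentration. The target entry grows at a feed F = 0.645 mM s⁻¹ between 20.0 s and 40.0 s, and this line, a reading with its scatter, starts from zero at a lag t₀ = 14.0 s.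

Now the flask. S takes 69.0 % of its charge, and the other 31.0 % can leave the solid state by passing on to target. My carried quantity is the solid-out time, t₀ plus the charge above S divided by F: 1.83 min. That is later than 1.5 min, so I expect solid present and the solution close to S then. It is earlier than 3.0 min, so after it the dissolved entry pays, and I expect F to slacken. So I expect the target at 3.0 min between 31.0 % and the straight line's 53.5 %, an estimated bracket and not a single figure.

The forecast gives, in the order asked, 49 %, 97 %, Friday's and 50 %, and says of its choice: “Rate is linear in gas saturation, so Friday's doubles it.”

The flask gives 42.6 % and 98.2 %. The strongest change is Friday's, worth 30 points, and Saturday's leaves 42.7 %.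

    dissolved substrate + reagent → target (k = 0.310 M⁻¹ s⁻¹)
    solid substrate ⇌ dissolved substrate, rate k2*(cs2 - [dissolved substrate]) while solid is left; crystals form when [dissolved substrate] > cs2 (solubility = 0.140 M, k = 0.230 s⁻¹)
    gas ⇌ reagent, rate k3*(csat - [reagent]) (kL = 0.0390 s⁻¹)
    dissolved substrate + target → side product (k = 0.00450 M⁻¹ s⁻¹)

In this flask, half of the dissolving up to 3.0 min is done by 0.0910 min, far sooner than half of the gas's way across to reagent up to that time, at 1.39 min. This flask holds 9.49 % solid at 1.50 min and 0 % at 3.00 min, and my estimated solid-out time of 1.83 min falls between those two moments. For the same charge left until 50 s, the line gives 11.6 % target and 19.4 % solid, and that flask holds 10.2 % target and 20.8 % solid.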